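The route rests on cutting C4–C5 and C9–C10 of the trans-decalin. Rings A and B carry the gem-dimethyl group on C4, the angular methyl on C10 and the carbon branch C11 on C9. This pattern is the folded image of an E-geranyl chain capped by a β-keto ester. Acyclic keto ester 4, one step from two bulk chemicals, is closed by a chiral proton source to decalone 5. That one operation forms two rings and two C–C bonds and sets C5, C9 and C10. The C8 ketone then places the C8=C9 alkene unambiguously. C11 is extended to a 2-methylene aldehyde. Cross-metathesis with an (R)-allylbutenolide made from methyl (R)-glycidate completes the E-enal.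

Key step: step 2

Numbering: drimane numbering for the decalin (C1–C10, C11 on C9), continued as C12, C13 (bears CHO), C14, C15, C16 (lactone stereocentre), C17 (bears CH2OH), C18, C19 (lactone C=O).

Assumption: the (R)-binaphthol ligand is taken to give the 5S,10S series, as it does with homogeranyl chains that end in arenes or oxygen nucleophiles; if the keto ester reverses this sense, the (S)-ligand is used and nothing else changes (the ligand is made in one operation from (R)-BINOL and 2-fluorobenzyl bromide and is recovered unchanged).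

Step 1
Reactants: 1 methyl acetoacetate; 2 geranyl bromide
Product: 4 methyl (6E)-7,11-dimethyl-3-oxododeca-6,10-dienoate, via acetoacetate dianion 3 (not isolated)
Conditions: NaH (1.1 equiv), THF, 0 °C; n-BuLi (1.05 equiv), 0 °C; 2, 0 °C to rt; aq. HCl
Reagents that add atoms: none
Why: Acetoacetate dianion alkylation, in which the more basic terminal carbanion displaces the primary allylic bromide by SN2, keeps the E alkene and creates no stereocentre.

Step 2
Reactants: 4 methyl (6E)-7,11-dimethyl-3-oxododeca-6,10-dienoate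
Product: 5 methyl (1R,4aS,8aS)-5,5,8a-trimethyl-2-oxodecahydronaphthalene-1-carboxylate
Conditions: 4 + SnCl4 (1.0 equiv), toluene, −78 °C; added to (R)-2'-(2-fluorobenzyloxy)-1,1'-binaphthalen-2-ol (2.0 equiv)/SnCl4 (1.8 equiv), toluene, −78 °C, 3 d; once 4 is consumed, 0 °C, 1 h; aq. NaHCO3
Reagents that add atoms: none
Why: Proposed new method: the tin-activated phenolic O–H of the chiral binaphthol protonates the isopropylidene alkene of 4 on one face to give the tertiary cation at the future C4, the CH carbon of the E alkene (future C5) attacks it, the new tertiary cation at C10 is trapped by the α-carbon of the tin-chelated enol (C9), and loss of the enol proton returns the acid, so the step is a net isomerisation. The closest known reaction types are the racemic SnCl4-promoted bicyclisation of geranyl β-keto esters and the cyclisation of homogeranyl arenes and phenols by Lewis-acid-assisted chiral Brønsted acids, and these two have not been combined. Ring A closes 6-endo at the central alkene (bond C4–C5) and ring B closes 6-endo at the enol C=C, enol-endo (bond C9–C10), each through a chair. C5 is fixed by the alkene face that the chiral acid selects in the protonation and first closure, C10 follows from anti addition across the E alkene (trans fusion, 10-methyl anti to 5-H), and C9 settles as the equatorial ester through enolisation and is erased in step 3. The step needs protonation at the terminal rather than the internal alkene and capture through carbon rather than oxygen: the isopropylidene end is the more accessible and lies farthest from the electron-poor tin chelate, and chelation occupies both carbonyl oxygens so that only C9 can attack. Because the dicarbonyl would otherwise strip SnCl4 from the ligand, one equivalent of SnCl4 is spent on it beforehand, the ligand is kept in excess over the remaining SnCl4, and the reaction is held at −78 °C, where the tin-only pathway should be slow.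

Step 3
Reactants: 5 methyl (1R,4aS,8aS)-5,5,8a-trimethyl-2-oxodecahydronaphthalene-1-carboxylate
Product: 7 methyl (4aS,8aS)-2-[(diethoxyphosphoryl)oxy]-5,5,8a-trimethyl-3,4,4a,5,6,7,8,8a-octahydronaphthalene-1-carboxylate, via sodium enolate 6 (not isolated)
Conditions: NaH (1.2 equiv), THF, 0 °C; (EtO)2P(O)Cl (1.3 equiv), 0 °C to rt
Reagents that add atoms: diethyl chlorophosphate, CCOP(=O)(Cl)OCC
Why: O-phosphorylation of a β-keto ester enolate locks the future alkene between C8 and C9 and removes the C9 centre while C5 and C10 stay untouched.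

Step 4
Reactants: 7 methyl (4aS,8aS)-2-[(diethoxyphosphoryl)oxy]-5,5,8a-trimethyl-3,4,4a,5,6,7,8,8a-octahydronaphthalene-1-carboxylate
Product: 8 methyl (4aS,8aS)-2,5,5,8a-tetramethyl-3,4,4a,5,6,7,8,8a-octahydronaphthalene-1-carboxylate (methyl drim-8-en-11-oate)
Conditions: Me2CuLi (3 equiv, from MeLi and CuBr·SMe2), Et2O, −78 to −20 °C; aq. NH4Cl
Reagents that add atoms: lithium dimethylcuprate, [Li+].C[Cu-]C
Why: Addition–elimination of a Gilman cuprate on a β-phosphoryloxy enoate (enol phosphate coupling) exchanges the phosphate for the C8 methyl, so the tetrasubstituted alkene can only lie at C8=C9.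

Step 5
Reactants: 8 methyl drim-8-en-11-oate
Product: 9 [(4aS,8aS)-2,5,5,8a-tetramethyl-3,4,4a,5,6,7,8,8a-octahydronaphthalen-1-yl]methanol (drim-8-en-11-ol)
Conditions: iBu2AlH (2.5 equiv), CH2Cl2, −78 to 0 °C; aq. potassium sodium tartrate
Reagents that add atoms: none
Why: 1,2-Reduction of the hindered conjugated ester by the aluminium hydride gives the primary allylic alcohol, and the tetrasubstituted alkene is inert.

Step 6
Reactants: 9 drim-8-en-11-ol
Product: 10 (4aS,8aS)-1-(bromomethyl)-2,5,5,8a-tetramethyl-3,4,4a,5,6,7,8,8a-octahydronaphthalene (11-bromodrim-8-ene)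
Conditions: PBr3 (0.4 equiv), pyridine (cat.), Et2O, −10 to 0 °C; used at once without chromatography
Reagents that add atoms: phosphorus tribromide, BrP(Br)Br
Why: Bromide displaces the phosphite ester of the primary allylic alcohol by SN2 in the cold, and the primary bromide is preferred over the transposed tertiary one at the fully substituted C8.

Step 7
Reactants: 10 11-bromodrim-8-ene; 11 2-methylprop-2-en-1-ol (methallyl alcohol)
Product: 13 2-methylidene-4-[(4aS,8aS)-2,5,5,8a-tetramethyl-3,4,4a,5,6,7,8,8a-octahydronaphthalen-1-yl]butan-1-ol, via dilithiated methallyl alcohol 12 (not isolated)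
Conditions: 11 (3 equiv), n-BuLi (6 equiv), TMEDA, Et2O–THF, 0 °C to rt; 10, THF, −78 to 0 °C; H2O
Reagents that add atoms: none
Why: Allyl–allyl SN2 alkylation forms C11–C12 without a regiochemical issue, because the two termini of the 2-(oxidomethyl)allyl anion are identical and SN2′ attack at the fully substituted C8 is blocked.

Step 8
Reactants: 13 2-methylidene-4-[(4aS,8aS)-2,5,5,8a-tetramethyl-3,4,4a,5,6,7,8,8a-octahydronaphthalen-1-yl]butan-1-ol
Product: 14 2-methylidene-4-[(4aS,8aS)-2,5,5,8a-tetramethyl-3,4,4a,5,6,7,8,8a-octahydronaphthalen-1-yl]butanal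
Conditions: MnO2 (activated, 20 equiv), CH2Cl2, rt; used promptly
Reagents that add atoms: none
Why: MnO2 oxidation is selective for the allylic alcohol, stops at the aldehyde and leaves both alkenes alone.

Step 9
Reactants: 15 methyl (2R)-oxirane-2-carboxylate (methyl (R)-glycidate)
Product: 16 methyl (2R)-2-hydroxypent-4-enoate
Conditions: CH2=CHMgBr (1.3 equiv), CuBr·SMe2 (10 mol %), THF, −78 to −40 °C; aq. NH4Cl
Reagents that add atoms: vinylmagnesium bromide, C=C[Mg]Br
Why: Copper-catalysed Grignard opening of the epoxide at its unsubstituted carbon (SN2) outruns ester attack in the cold, and the future C16 centre comes unchanged from the chiral pool because its C–O bond is not broken.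

Step 10
Reactants: 16 methyl (2R)-2-hydroxypent-4-enoate
Product: 17 methyl (2R)-2-(acetyloxy)pent-4-enoate
Conditions: Ac2O (1.5 equiv), pyridine, DMAP (cat.), CH2Cl2, 0 °C to rt
Reagents that add atoms: acetic anhydride, CC(=O)OC(C)=O
Why: DMAP-catalysed acetylation of the secondary alcohol brings in C18 and C19 with retention at C16.

Step 11
Reactants: 17 methyl (2R)-2-(acetyloxy)pent-4-enoate
Product: 18 (5R)-4-hydroxy-5-(prop-2-en-1-yl)furan-2(5H)-one (5-allyltetronic acid)
Conditions: LiN(SiMe3)2 (2.5 equiv), THF, −78 to −20 °C; 1 M HCl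
Reagents that add atoms: none
Why: Dieckmann-type intramolecular Claisen condensation of the kinetically formed acetate enolate onto the methyl ester closes the lactone, and the delocalised tetronate anion that results shields C16–H from epimerisation.

Step 12
Reactants: 18 (5R)-4-hydroxy-5-(prop-2-en-1-yl)furan-2(5H)-one
Product: 19 (2R)-5-oxo-2-(prop-2-en-1-yl)-2,5-dihydrofuran-3-yl trifluoromethanesulfonate
Conditions: Tf2O (1.1 equiv), iPr2NEt (1.2 equiv), CH2Cl2, −78 °C
Reagents that add atoms: trifluoromethanesulfonic anhydride, O=S(=O)(OS(=O)(=O)C(F)(F)F)C(F)(F)F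
Why: O-sulfonylation of the vinylogous acid at low temperature gives the vinyl triflate without touching C16.

Step 13
Reactants: 19 (2R)-5-oxo-2-(prop-2-en-1-yl)-2,5-dihydrofuran-3-yl trifluoromethanesulfonate
Product: 20 (5R)-4-(hydroxymethyl)-5-(prop-2-en-1-yl)furan-2(5H)-one
Conditions: Bu3SnCH2OH (1.2 equiv), Pd(PPh3)4 (5 mol %), LiCl (3 equiv), THF, 65 °C
Reagents that add atoms: (tributylstannyl)methanol, CCCC[Sn](CCCC)(CCCC)CO
Why: Stille coupling (oxidative addition of zerovalent palladium into the C–OTf bond, preferential transfer of the α-oxygenated CH2OH group, reductive elimination) installs the hydroxymethyl group on C17 under base-free conditions that spare C16.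

Step 14
Reactants: 14 2-methylidene-4-[(4aS,8aS)-2,5,5,8a-tetramethyl-3,4,4a,5,6,7,8,8a-octahydronaphthalen-1-yl]butanal; 20 (5R)-4-(hydroxymethyl)-5-(prop-2-en-1-yl)furan-2(5H)-one
Product: 21 (2E)-4-[(2R)-3-(hydroxymethyl)-5-oxo-2,5-dihydrofuran-2-yl]-2-{2-[(4aS,8aS)-2,5,5,8a-tetramethyl-3,4,4a,5,6,7,8,8a-octahydronaphthalen-1-yl]ethyl}but-2-enal (target)
Conditions: 20 (2 equiv), second-generation Hoveyda–Grubbs catalyst RuCl2(H2IMes)(=CH-C6H4-2-OiPr) (10 mol %), 1,4-benzoquinone (20 mol %), CH2Cl2, 40 °C, N2 sparge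
Reagents that add atoms: none
Why: Olefin cross-metathesis of a terminal alkene with a 2-alkylacrolein forms C13=C14 as the more stable E-enal (CHO trans to C15); the tetrasubstituted C8=C9 and the electron-poor butenolide alkene are spectators, and the neutral medium avoids epimerisation at C16 and vinylogous elimination of the lactone carboxylate.

Compound list
1 | methyl acetoacetate | COC(=O)CC(C)=O | starting material
2 | geranyl bromide, (2E)-1-bromo-3,7-dimethylocta-2,6-diene | CC(C)=CCC/C(C)=C/CBr | starting material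
3 | sodium lithium dianion of methyl acetoacetate | [Na+].[Li+].C=C([O-])C=C([O-])OC | intermediate
4 | methyl (6E)-7,11-dimethyl-3-oxododeca-6,10-dienoate | COC(=O)CC(=O)CC/C=C(\C)CCC=C(C)C | intermediate
5 | methyl (1R,4aS,8aS)-5,5,8a-trimethyl-2-oxodecahydronaphthalene-1-carboxylate | O=C1[C@H](C(=O)OC)[C@@]2(C)CCCC(C)(C)[C@@H]2CC1 | intermediate
6 | sodium enolate of 5 | [Na+].[O-]C1=C(C(=O)OC)[C@@]2(C)CCCC(C)(C)[C@@H]2CC1 | intermediate
7 | methyl (4aS,8aS)-2-[(diethoxyphosphoryl)oxy]-5,5,8a-trimethyl-3,4,4a,5,6,7,8,8a-octahydronaphthalene-1-carboxylate | CCOP(=O)(OCC)OC1=C(C(=O)OC)[C@@]2(C)CCCC(C)(C)[C@@H]2CC1 | intermediate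
8 | methyl (4aS,8aS)-2,5,5,8a-tetramethyl-3,4,4a,5,6,7,8,8a-octahydronaphthalene-1-carboxylate | CC1=C(C(=O)OC)[C@@]2(C)CCCC(C)(C)[C@@H]2CC1 | intermediate
9 | [(4aS,8aS)-2,5,5,8a-tetramethyl-3,4,4a,5,6,7,8,8a-octahydronaphthalen-1-yl]methanol | CC1=C(CO)[C@@]2(C)CCCC(C)(C)[C@@H]2CC1 | intermediate
10 | (4aS,8aS)-1-(bromomethyl)-2,5,5,8a-tetramethyl-3,4,4a,5,6,7,8,8a-octahydronaphthalene | CC1=C(CBr)[C@@]2(C)CCCC(C)(C)[C@@H]2CC1 | intermediate
11 | 2-methylprop-2-en-1-ol | C=C(C)CO | starting material
12 | dilithiated 2-methylprop-2-en-1-ol | [Li+].[Li+].[CH2-]C(=C)C[O-] | intermediate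
13 | 2-methylidene-4-[(4aS,8aS)-2,5,5,8a-tetramethyl-3,4,4a,5,6,7,8,8a-octahydronaphthalen-1-yl]butan-1-ol | CC1=C(CCC(=C)CO)[C@@]2(C)CCCC(C)(C)[C@@H]2CC1 | intermediate
14 | 2-methylidene-4-[(4aS,8aS)-2,5,5,8a-tetramethyl-3,4,4a,5,6,7,8,8a-octahydronaphthalen-1-yl]butanal | CC1=C(CCC(=C)C=O)[C@@]2(C)CCCC(C)(C)[C@@H]2CC1 | intermediate
15 | methyl (2R)-oxirane-2-carboxylate | COC(=O)[C@H]1CO1 | starting material
16 | methyl (2R)-2-hydroxypent-4-enoate | C=CC[C@@H](O)C(=O)OC | intermediate
17 | methyl (2R)-2-(acetyloxy)pent-4-enoate | C=CC[C@@H](OC(C)=O)C(=O)OC | intermediate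
18 | (5R)-4-hydroxy-5-(prop-2-en-1-yl)furan-2(5H)-one | C=CC[C@H]1OC(=O)C=C1O | intermediate
19 | (2R)-5-oxo-2-(prop-2-en-1-yl)-2,5-dihydrofuran-3-yl trifluoromethanesulfonate | C=CC[C@H]1OC(=O)C=C1OS(=O)(=O)C(F)(F)F | intermediate
20 | (5R)-4-(hydroxymethyl)-5-(prop-2-en-1-yl)furan-2(5H)-one | C=CC[C@H]1OC(=O)C=C1CO | intermediate
21 | (2E)-4-[(2R)-3-(hydroxymethyl)-5-oxo-2,5-dihydrofuran-2-yl]-2-{2-[(4aS,8aS)-2,5,5,8a-tetramethyl-3,4,4a,5,6,7,8,8a-octahydronaphthalen-1-yl]ethyl}but-2-enal | CC1=C(CC/C(C=O)=C\C[C@H]2OC(=O)C=C2CO)[C@@]2(C)CCCC(C)(C)[C@@H]2CC1 | target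

Total step count: 14. Longest linear sequence: 9 (steps 1–8 and 14); steps 9–13 run in parallel.

Steps most likely to fail

Step 2. SnCl4 may migrate from the chiral ligand to the dicarbonyl, so that achiral proton initiation erodes the enantiomeric purity. The C10 cation may also lose a proton before ring B closes. The fallback replaces asymmetric induction by resolution and uses known chemistry; it runs from 4 back to 5. Compound 4 is cyclised with SnCl4 alone (CH2Cl2, 0 °C to rt), which gives 5 together with its mirror image, methyl (1S,4aR,8aR)-5,5,8a-trimethyl-2-oxodecahydronaphthalene-1-carboxylate F1. Condensation of this racemate with (R)-1-phenylethylamine (AcOH cat., toluene, Dean–Stark) erases C9 and gives two diastereomeric, hydrogen-bonded β-enamino esters: the (4aS,8aS) enamino ester F2 and the (4aR,8aR) enamino ester F3. These are separated by crystallisation or chromatography. Mild hydrolysis of F2 (1 M HCl, THF, rt) returns 5.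

Step 7. The strongly basic dianion may cause elimination, halogen–metal exchange or homocoupling of the hindered, labile allylic bromide. The fallback uses a soft organocopper coupling followed by a Mannich-type methylenation; it runs from 10 to 14. Compound 10 is coupled with [2-(1,3-dioxolan-2-yl)ethyl]magnesium bromide (Li2CuCl4, 3 mol %, THF, −20 °C to rt) to give 2-{3-[(4aS,8aS)-2,5,5,8a-tetramethyl-3,4,4a,5,6,7,8,8a-octahydronaphthalen-1-yl]propyl}-1,3-dioxolane F4. Hydrolysis (1 M HCl, THF, rt) gives 4-[(4aS,8aS)-2,5,5,8a-tetramethyl-3,4,4a,5,6,7,8,8a-octahydronaphthalen-1-yl]butanal F5. α-Methylenation with aqueous formaldehyde (pyrrolidine and propionic acid, 10 mol % each, iPrOH, 45 °C) then gives 14.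

Step 14. The 1,1-disubstituted, electron-poor alkene of 14 may engage too slowly, so that self-metathesis and double-bond migration of 20 take over. The fallback replaces metathesis by an acid-mediated crossed aldol condensation; it runs from 10 and 20 to 21.
- Compound 10 is taken to the butanal F5 as described under step 7. TBSOTf/Et3N (CH2Cl2, 0 °C) converts it into its (Z)-tert-butyldimethylsilyl enol ether F6.
- In parallel, 20 is silylated (TBSCl, imidazole, DMF) to (5R)-4-({[tert-butyl(dimethyl)silyl]oxy}methyl)-5-(prop-2-en-1-yl)furan-2(5H)-one F7. Ozone (CH2Cl2, −78 °C; Me2S) cleaves only its terminal alkene and gives [(2R)-3-({[tert-butyl(dimethyl)silyl]oxy}methyl)-5-oxo-2,5-dihydrofuran-2-yl]acetaldehyde F8.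
- Mukaiyama aldol addition of F6 to F8 (BF3·OEt2, CH2Cl2, −78 °C) should give the β-hydroxy aldehyde F9 as a mixture at its two new centres.
- Both new centres vanish on acid-catalysed dehydration (p-TsOH cat., toluene, 40 °C), which leads to the more stable E-enal, the tert-butyldimethylsilyl ether of the target F10.
- HF·pyridine (THF, 0 °C) then frees 21. No strong base meets the enal–butenolide array.

Further compounds
F1 | step 2 | methyl (1S,4aR,8aR)-5,5,8a-trimethyl-2-oxodecahydronaphthalene-1-carboxylate | O=C1[C@@H](C(=O)OC)[C@]2(C)CCCC(C)(C)[C@H]2CC1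
F2 | step 2 | methyl (4aS,8aS)-5,5,8a-trimethyl-2-{[(1R)-1-phenylethyl]amino}-3,4,4a,5,6,7,8,8a-octahydronaphthalene-1-carboxylate | C[C@@H](NC1=C(C(=O)OC)[C@@]2(C)CCCC(C)(C)[C@@H]2CC1)c1ccccc1
F3 | step 2 | methyl (4aR,8aR)-5,5,8a-trimethyl-2-{[(1R)-1-phenylethyl]amino}-3,4,4a,5,6,7,8,8a-octahydronaphthalene-1-carboxylate | C[C@@H](NC1=C(C(=O)OC)[C@]2(C)CCCC(C)(C)[C@H]2CC1)c1ccccc1
F4 | step 7 | 2-{3-[(4aS,8aS)-2,5,5,8a-tetramethyl-3,4,4a,5,6,7,8,8a-octahydronaphthalen-1-yl]propyl}-1,3-dioxolane | CC1=C(CCCC3OCCO3)[C@@]2(C)CCCC(C)(C)[C@@H]2CC1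
F5 | step 7 | 4-[(4aS,8aS)-2,5,5,8a-tetramethyl-3,4,4a,5,6,7,8,8a-octahydronaphthalen-1-yl]butanal | CC1=C(CCCC=O)[C@@]2(C)CCCC(C)(C)[C@@H]2CC1
F6 | step 14 | tert-butyl(dimethyl){[(1Z)-4-[(4aS,8aS)-2,5,5,8a-tetramethyl-3,4,4a,5,6,7,8,8a-octahydronaphthalen-1-yl]but-1-en-1-yl]oxy}silane | CC1=C(CC/C=C\O[Si](C)(C)C(C)(C)C)[C@@]2(C)CCCC(C)(C)[C@@H]2CC1
F7 | step 14 | (5R)-4-({[tert-butyl(dimethyl)silyl]oxy}methyl)-5-(prop-2-en-1-yl)furan-2(5H)-one | C=CC[C@H]1OC(=O)C=C1CO[Si](C)(C)C(C)(C)C
F8 | step 14 | [(2R)-3-({[tert-butyl(dimethyl)silyl]oxy}methyl)-5-oxo-2,5-dihydrofuran-2-yl]acetaldehyde | O=CC[C@H]1OC(=O)C=C1CO[Si](C)(C)C(C)(C)C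
F9 | step 14 | 4-[(2R)-3-({[tert-butyl(dimethyl)silyl]oxy}methyl)-5-oxo-2,5-dihydrofuran-2-yl]-3-hydroxy-2-{2-[(4aS,8aS)-2,5,5,8a-tetramethyl-3,4,4a,5,6,7,8,8a-octahydronaphthalen-1-yl]ethyl}butanal (mixture at C2 and C3) | CC1=C(CCC(C=O)C(O)C[C@H]3OC(=O)C=C3CO[Si](C)(C)C(C)(C)C)[C@@]2(C)CCCC(C)(C)[C@@H]2CC1
F10 | step 14 | tert-butyldimethylsilyl ether of 21 | CC1=C(CC/C(C=O)=C\C[C@H]3OC(=O)C=C3CO[Si](C)(C)C(C)(C)C)[C@@]2(C)CCCC(C)(C)[C@@H]2CC1
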